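The earlier runs and the new flask were generated by integration with made-up constants; noise was put on by code.

Amounts of Q can be compared as what is still missing: the shortfall 100 − Q, in percent of the G charged, counted in decades, where one decade is a shortfall divided by 10.

| flask | G | J | remark | time |
|---|---|---|---|---|
| autumn | 0.17 M | 1.9 equiv | run made earlier |  |
| noon | 0.17 M | 4.9 equiv | run made earlier |  |
| summer | 0.17 M | 12 equiv | run made earlier |  |
| birch | 0.17 M | 10.0 equiv |  | 2.0 min |
| cedar | 0.17 M | 2.50 equiv |  | 6.0 min |

| run | time / min | Q / % | G / % |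
|---|---|---|---|
| autumn | 0.250 | 2.3 | 78.9 |
| autumn | 0.500 | 2.8 | 63.6 |
| autumn | 1.33 | 13.1 | 42.4 |
| autumn | 3.00 | 27.7 | 29.9 |
| noon | 0.417 | 13.0 | 45.8 |
| noon | 1.00 | 36.1 | 26.6 |
| noon | 2.00 | 59.4 | 16.0 |
| noon | 3.00 | 71.3 | 9.7 |
| summer | 0.417 | 43.8 | 19.2 |
| summer | 1.00 | 80.0 | 5.8 |
| summer | 2.00 | 94.2 | 0.8 |
| summer | 3.00 | 95.4 | 0.6 |

(standard deviation of a reading: 0.5 percentage points)

1. which one finishes higher in amount of Q, in percent of the G charged ("neither" within 2 percentage points) (birch / cedar / neither)
2. amount of Q at the end, in percent of the G charged, birch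
3. amount of Q at the end, in percent of the G charged, cedar



Decades per minute up to the last reading come to 0.0470 min⁻¹ in autumn and 0.181 min⁻¹ in noon, so between these runs they rise as J to the power 1.42, an apparent order. At 2.50 equiv that power gives 0.0694 min⁻¹: this is cedar's decade rate n, the decades of shortfall removed per minute.

For birch, noon and summer at 2.00 min stand at 0.391 and 1.24 decades. That is order 1.28, and it gives 89.5% of Q in birch.

Two chemists dispute cedar. The first holds n constant through a run, a straight pseudo-first-order line, which puts cedar at 61.7%. The second objects that each Q holds two J, so J is used up as Q forms, and cedar's 2.50 equiv has less to spare than noon's 4.9 equiv. Noon's line already bends: its third minute runs at 0.770 of the mean of its first two. Applying that ratio to cedar's second half gives 57.2%, and this is my reckoning.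

The forecast says birch, with 89% (85% to 93%) for birch and, by “Stepping by hand from 3 to 6 min”, 61% (53% to 68%) for cedar, beside the first chemist's number.

The flask gives birch, with 89.8% in birch and 55.5% in cedar.

    G + J ⇌ X + Z (K = 0.440, k = 0.0400 L mol⁻¹ s⁻¹)
    Z + J ⇌ X + Q (K = 33.0, k = 0.0280 L mol⁻¹ s⁻¹)
    2 G → D (k = 0.0130 L mol⁻¹ s⁻¹)
    X → E (k = 0.00310 s⁻¹)
    Q → L (k = 1.90 × 10⁻⁶ s⁻¹)

Cedar's n over its run was 0.0586 min⁻¹, lower than 0.0694 min⁻¹, and its line bent deeper than noon's ratio allowed, since 57.2% stands 1.7 percentage points above the result. In birch at 2.00 min the second exchange by itself, both ways together, relaxes with a half-life of 0.293 min, short against the 2.0 min of the run. With 81.6% of its J left, against 51.3% in cedar, birch is the first chemist's region.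

Birch's n is 0.496 min⁻¹, and on a straight line it gives 43.5% of Q for the neighbour, birch stopped at 30 s. That flask holds 42.9%, with 88% of its J left.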